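**Plan**

1. Retrosynthesis first frees O4 from a silyl group, then cuts the two aryl–CH2 bonds C3–C1′ and C5–C1″ in one operation (double retro-Claisen) back to a 2,6-bis(2-methylbut-3-en-2-yl) ether. The two tertiary O–C bonds are then cut to a 2,6-diol and a C5 alkynyl carbonate.
2. Enabling feature: in the phloroglucinol ring (C1 carries the benzoyl group, C2/C4/C6 the oxygens) C3 and C5 each lie ortho to an oxygen-bearing carbon (C2, C6) whose other ortho neighbour is the quaternary C1. An allyl group on O2 or O6 can therefore settle only at C3 or C5.
3. Forward order: silylate O4 of the purchased benzophenone, hang two C5 units on O2 and O6 as tertiary propargyl ethers, semihydrogenate, heat (both C–C bonds form), desilylate. Both rings are bought; none is built.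
4. Stereochemistry: the target has no stereocentre and no E/Z-defined alkene (each prenyl alkene ends in a gem-dimethyl group). Allyl inversion in the sigmatropic shift supplies the linear prenyl groups.

Key step: step 5

Assumption: the cyclohexadienones passed through in the rearrangement form as racemates and lose their sp3 ring carbon on enolisation, so they are drawn without configuration; ring positions are counted from the benzoyl-bearing carbon as C1.

**Step 1**
Reactants: 1 2,4,6-trihydroxybenzophenone; 2 chlorotriisopropylsilane
Product: 3 [2,6-dihydroxy-4-(triisopropylsilyloxy)phenyl](phenyl)methanone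
Conditions: TIPSCl (1.05 equiv), imidazole (2.2 equiv), CH2Cl2–DMF, −20 → 0 °C
Reagents that add atoms: chlorotriisopropylsilane (2), CC(C)[Si](Cl)(C(C)C)C(C)C
Why: Regioselective phenol silylation: the 4-hydroxyl is the most acidic and the only one neither flanked by the twisted benzoyl group nor tied into the hydrogen bond to the ketone, so one equivalent of the bulky silyl chloride should react there alone.

**Step 2**
Reactants: 4 2-methylbut-3-yn-2-ol; 5 di-tert-butyl dicarbonate
Product: 7 tert-butyl 2-methylbut-3-yn-2-yl carbonate, via lithium 2-methylbut-3-yn-2-olate 6 (not isolated)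
Conditions: n-BuLi (1.0 equiv), THF, −78 °C; then Boc2O, −78 °C → rt
Reagents that add atoms: di-tert-butyl dicarbonate (5), CC(C)(C)OC(=O)OC(C)(C)C
Why: O-Acylation of a lithium alkoxide with Boc2O is a standard carbonate synthesis for tertiary propargylic alcohols, and one equivalent of n-BuLi removes only the O–H proton, not the far less acidic alkyne C–H.

**Step 3**
Reactants: 3 [2,6-dihydroxy-4-(triisopropylsilyloxy)phenyl](phenyl)methanone; 7 tert-butyl 2-methylbut-3-yn-2-yl carbonate
Product: 9 [2,6-bis(2-methylbut-3-yn-2-yloxy)-4-(triisopropylsilyloxy)phenyl](phenyl)methanone, via mono-propargyl ether 8 (not isolated)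
Conditions: 7 (2.6 equiv), CuCl2·2H2O (2 mol%), DBU (3 equiv), MeCN, 0 °C → rt
Reagents that add atoms: tert-butyl 2-methylbut-3-yn-2-yl carbonate (7), CC(C)(C)OC(=O)OC(C)(C)C#C
Why: Copper-catalysed propargylic etherification of phenols: a copper acetylide ionises the tertiary carbonate to a copper allenylidene, which the DBU-generated phenoxide captures at the quaternary carbon; the method is known to reach hindered and carbonyl-chelated phenols, and its only by-products (CO2 and tert-butanol) should not threaten the aryl silyl ether.

**Step 4**
Reactants: 9 [2,6-bis(2-methylbut-3-yn-2-yloxy)-4-(triisopropylsilyloxy)phenyl](phenyl)methanone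
Product: 11 [2,6-bis(2-methylbut-3-en-2-yloxy)-4-(triisopropylsilyloxy)phenyl](phenyl)methanone, via half-reduced enyne diether 10 (not isolated)
Conditions: H2 (1 atm), Pd/CaCO3 poisoned with Pb(OAc)2 (Lindlar catalyst), quinoline, EtOAc, rt; stopped after 2 equiv H2
Reagents that add atoms: none
Why: Lindlar semihydrogenation should stop each terminal alkyne at the vinyl stage when quinoline is present and uptake is halted at two equivalents, while the diaryl ketone, the aryl silyl ether and the tertiary C–O bonds are inert at room temperature, where the product ether does not yet rearrange.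

**Step 5**
Reactants: 11 [2,6-bis(2-methylbut-3-en-2-yloxy)-4-(triisopropylsilyloxy)phenyl](phenyl)methanone
Product: 15 [2,6-dihydroxy-3,5-bis(3-methylbut-2-enyl)-4-(triisopropylsilyloxy)phenyl](phenyl)methanone, via first dienone 12 (not isolated), via monoprenyl phenol 13 (not isolated), via second dienone 14 (not isolated)
Conditions: PhMe (degassed), 110 °C, sealed tube, base-washed glass
Reagents that add atoms: none
Why: Each 2-methylbut-3-en-2-yl aryl ether undergoes a concerted suprafacial [3,3] sigmatropic shift through a chair-like six-membered transition state in which the vinyl CH2 terminus bonds to the free ortho carbon (C3, then C5) while the tertiary O–C bond breaks, and the cyclohexa-2,4-dienones 12 and 14 enolise at once to phenols held by a hydrogen bond to the benzoyl oxygen. The closest known reaction is the aromatic Claisen rearrangement of aryl 1,1-dimethylallyl ethers to ortho-prenyl phenols, which runs near 100 °C because the gem-dimethyl group and the weak, crowded tertiary C–O bond lower the barrier. No ring is closed and no stereocentre is created; the transient sp3 carbon of each dienone disappears on enolisation, and allyl inversion turns the branched O-allyl group into the linear prenyl group. The step needs carbon-over-oxygen and ortho-over-para selectivity: the intramolecular path delivers exactly one prenyl group per oxygen, and because C1 carries the benzoyl group a shift towards C1 gives a dienone that cannot enolise and reverts, so each group can settle only at C3 or C5. Neutral, degassed toluene at moderate temperature is chosen so that neither ionisation of the tertiary ether (loss of isoprene) nor acid-promoted chroman closure of the new ortho-prenyl phenols competes.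

**Step 6**
Reactants: 15 [2,6-dihydroxy-3,5-bis(3-methylbut-2-enyl)-4-(triisopropylsilyloxy)phenyl](phenyl)methanone
Product: 16 clusiaphenone B, [2,4,6-trihydroxy-3,5-bis(3-methylbut-2-enyl)phenyl](phenyl)methanone
Conditions: TBAF (1.2 equiv), AcOH (1.2 equiv), THF, 0 °C
Reagents that add atoms: none
Why: Fluoride-induced desilylation of an aryl silyl ether, fast here because the departing phenoxide is part of a vinylogous acid; the acetic acid buffer should keep the prenylated acylphloroglucinol from base-promoted oxidation or cyclisation.

**Compound list**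

1 | 2,4,6-trihydroxybenzophenone | O=C(c1ccccc1)c1c(O)cc(O)cc1O | starting material
2 | chlorotriisopropylsilane | CC(C)[Si](Cl)(C(C)C)C(C)C | starting material
3 | [2,6-dihydroxy-4-(triisopropylsilyloxy)phenyl](phenyl)methanone | O=C(c1ccccc1)c1c(O)cc(O[Si](C(C)C)(C(C)C)C(C)C)cc1O | intermediate
4 | 2-methylbut-3-yn-2-ol | CC(C)(O)C#C | starting material
5 | di-tert-butyl dicarbonate | CC(C)(C)OC(=O)OC(=O)OC(C)(C)C | starting material
6 | lithium 2-methylbut-3-yn-2-olate | [Li+].CC(C)([O-])C#C | intermediate
7 | tert-butyl 2-methylbut-3-yn-2-yl carbonate | CC(C)(C)OC(=O)OC(C)(C)C#C | intermediate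
8 | [2-hydroxy-6-(2-methylbut-3-yn-2-yloxy)-4-(triisopropylsilyloxy)phenyl](phenyl)methanone | O=C(c1ccccc1)c1c(O)cc(O[Si](C(C)C)(C(C)C)C(C)C)cc1OC(C)(C)C#C | intermediate
9 | [2,6-bis(2-methylbut-3-yn-2-yloxy)-4-(triisopropylsilyloxy)phenyl](phenyl)methanone | O=C(c1ccccc1)c1c(OC(C)(C)C#C)cc(O[Si](C(C)C)(C(C)C)C(C)C)cc1OC(C)(C)C#C | intermediate
10 | [2-(2-methylbut-3-en-2-yloxy)-6-(2-methylbut-3-yn-2-yloxy)-4-(triisopropylsilyloxy)phenyl](phenyl)methanone | O=C(c1ccccc1)c1c(OC(C)(C)C=C)cc(O[Si](C(C)C)(C(C)C)C(C)C)cc1OC(C)(C)C#C | intermediate
11 | [2,6-bis(2-methylbut-3-en-2-yloxy)-4-(triisopropylsilyloxy)phenyl](phenyl)methanone | O=C(c1ccccc1)c1c(OC(C)(C)C=C)cc(O[Si](C(C)C)(C(C)C)C(C)C)cc1OC(C)(C)C=C | intermediate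
12 | 2-benzoyl-3-(2-methylbut-3-en-2-yloxy)-6-(3-methylbut-2-enyl)-5-(triisopropylsilyloxy)cyclohexa-2,4-dien-1-one (racemic) | O=C(c1ccccc1)C1=C(OC(C)(C)C=C)C=C(O[Si](C(C)C)(C(C)C)C(C)C)C(CC=C(C)C)C1=O | intermediate
13 | [2-hydroxy-3-(3-methylbut-2-enyl)-6-(2-methylbut-3-en-2-yloxy)-4-(triisopropylsilyloxy)phenyl](phenyl)methanone | O=C(c1ccccc1)c1c(O)c(CC=C(C)C)c(O[Si](C(C)C)(C(C)C)C(C)C)cc1OC(C)(C)C=C | intermediate
14 | 2-benzoyl-3-hydroxy-4,6-bis(3-methylbut-2-enyl)-5-(triisopropylsilyloxy)cyclohexa-2,4-dien-1-one (racemic) | O=C(c1ccccc1)C1=C(O)C(CC=C(C)C)=C(O[Si](C(C)C)(C(C)C)C(C)C)C(CC=C(C)C)C1=O | intermediate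
15 | [2,6-dihydroxy-3,5-bis(3-methylbut-2-enyl)-4-(triisopropylsilyloxy)phenyl](phenyl)methanone | O=C(c1ccccc1)c1c(O)c(CC=C(C)C)c(O[Si](C(C)C)(C(C)C)C(C)C)c(CC=C(C)C)c1O | intermediate
16 | clusiaphenone B, [2,4,6-trihydroxy-3,5-bis(3-methylbut-2-enyl)phenyl](phenyl)methanone | CC(C)=CCc1c(O)c(CC=C(C)C)c(O)c(C(=O)c2ccccc2)c1O | target

**Count**

Total steps: 6. Longest linear sequence: 5 (steps 1, 3, 4, 5, 6; step 2 is a one-step side branch that joins at step 3).

**Steps most likely to fail**

Step 3. The second etherification may stall at the hydroxyl that is hydrogen-bonded to the ketone and crowded by the benzoyl group, and long exposure to DBU may strip or shift the aryl silyl group. The fallback sets out from 3 and comes back to the route at 15, introducing the two C5 units one at a time so that each etherification meets a hydroxyl that is not locked in the hydrogen bond.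
- Compound 3 would be treated with one equivalent of 7 under the copper conditions and the reaction stopped at the mono-ether 8, which is isolated.
- Lindlar semihydrogenation would give [2-hydroxy-6-(2-methylbut-3-en-2-yloxy)-4-(triisopropylsilyloxy)phenyl](phenyl)methanone F1.
- Heating F1 in toluene would move the allyl group to the adjacent free carbon by way of 2-benzoyl-3-hydroxy-6-(3-methylbut-2-enyl)-5-(triisopropylsilyloxy)cyclohexa-2,4-dien-1-one F2, giving [2,6-dihydroxy-3-(3-methylbut-2-enyl)-4-(triisopropylsilyloxy)phenyl](phenyl)methanone F3.
- In that diol the ketone can hold only one hydroxyl at a time, and the oxygen remote from the new prenyl group is the less hindered. A second copper-catalysed etherification with 7 should therefore give [2-hydroxy-3-(3-methylbut-2-enyl)-6-(2-methylbut-3-yn-2-yloxy)-4-(triisopropylsilyloxy)phenyl](phenyl)methanone F4.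
- Semihydrogenation of F4 (the trisubstituted prenyl alkene is inert to the poisoned catalyst) would give 13 as an isolated compound, and heating would give 15 through 14.

Step 5. Heat may ionise the tertiary ether so that isoprene is lost instead of transferred, a group may travel on from the blocked C1 to the para carbon, or traces of acid may close a chroman onto a new phenol. The fallback sets out from 1 and comes back at 16 and gives up the oxygen-to-carbon transfer. Compound 1 would be C-prenylated twice with 1-bromo-3-methylbut-2-ene (about 2 equiv) in aqueous KOH at 0 °C. This is the known carbon alkylation of acylphloroglucinol phenoxides in water, where hydrogen bonding to the oxygens steers the electrophile to C3 and C5. It reaches the target in one operation, at the price of separating under- and over-prenylated and O-prenylated material; it makes no compound outside the list (F0).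

Step 4. Hydrogen uptake may run past the alkene at one of the two vinyl groups, or a tertiary propargylic C–O bond may undergo hydrogenolysis on palladium. The fallback sets out from 3 and comes back at 11 and avoids hydrogen by installing the allyl ethers directly.
- Commercial 2-methylbut-3-en-2-ol would be deprotonated with n-BuLi to lithium 2-methylbut-3-en-2-olate F5 and acylated with 5 to give tert-butyl 2-methylbut-3-en-2-yl carbonate F6.
- Tsuji–Trost O-allylation of 3 with F6 and Pd(PPh3)4 (a zerovalent palladium catalyst) in THF at 0 °C would follow. Ionisation gives a 1,1-dimethylallyl palladium cation and tert-butoxide, which deprotonates the phenol; the phenoxide attacks the more substituted allyl terminus under kinetic control and should give the bis(tertiary allyl) ether 11 without passing through 9.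
- The reaction would be stopped early, since prolonged contact with the catalyst isomerises such ethers to the linear O-prenyl isomers.

**Further compounds**

F1 | step 3 | [2-hydroxy-6-(2-methylbut-3-en-2-yloxy)-4-(triisopropylsilyloxy)phenyl](phenyl)methanone | O=C(c1ccccc1)c1c(O)cc(O[Si](C(C)C)(C(C)C)C(C)C)cc1OC(C)(C)C=C
F2 | step 3 | 2-benzoyl-3-hydroxy-6-(3-methylbut-2-enyl)-5-(triisopropylsilyloxy)cyclohexa-2,4-dien-1-one (racemic) | O=C(c1ccccc1)C1=C(O)C=C(O[Si](C(C)C)(C(C)C)C(C)C)C(CC=C(C)C)C1=O
F3 | step 3 | [2,6-dihydroxy-3-(3-methylbut-2-enyl)-4-(triisopropylsilyloxy)phenyl](phenyl)methanone | O=C(c1ccccc1)c1c(O)cc(O[Si](C(C)C)(C(C)C)C(C)C)c(CC=C(C)C)c1O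
F4 | step 3 | [2-hydroxy-3-(3-methylbut-2-enyl)-6-(2-methylbut-3-yn-2-yloxy)-4-(triisopropylsilyloxy)phenyl](phenyl)methanone | O=C(c1ccccc1)c1c(O)c(CC=C(C)C)c(O[Si](C(C)C)(C(C)C)C(C)C)cc1OC(C)(C)C#C
F5 | step 4 | lithium 2-methylbut-3-en-2-olate | [Li+].CC(C)([O-])C=C
F6 | step 4 | tert-butyl 2-methylbut-3-en-2-yl carbonate | CC(C)(C)OC(=O)OC(C)(C)C=C
F0 | step 5 | none | none
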